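**Plan**
1. Retrosynthesis: the last cut is the C8–O–CH3 ether. The next is C8–C8a of ring A, traced back through a ketene to the C1–C4 bond of a cyclobutenone. The third is C4a–C5, between a C5-metallated 3-methoxy-2-phenyl-4-pyranone and dimethyl squarate.
2. Enabling feature: C5(OH)–C6(OMe)–C7(OMe)–C8(O) of ring A are four adjacent oxygen-bearing carbons, the carbon set of a squarate ester. Ring A shares the C4a=C8a bond with ring C, which is simply the C5=C6 alkene of a monocyclic 4-pyranone.
3. Forward order: ring C first (furan to 3-hydroxy-4-pyranone), then O-methylation, C5 iodination, I/Mg exchange and 1,2-addition to the squarate (C4a–C5). Thermal ring opening and 6π closure then build ring A (C8–C8a), and 8-O-methylation finishes.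
4. Stereochemistry: the target has no stereogenic element. The carbinol, hemiacetal and ring-fusion centres met on the way are racemic and are erased by aromatisation.

Key step: step 6

Assumption: the target is achiral (no stereocentre, no hindered axis), so "single enantiomer" needs no control and all intermediates are used racemic.

**Step 1**
Reactants: 1 furfural; 2 bromobenzene
Product: 4 furan-2-yl(phenyl)methanol (racemic), via phenylmagnesium bromide 3 (not isolated)
Conditions: Mg, THF, reflux; then 1, 0 °C; aq NH4Cl
Reagents that add atoms: none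
Why: Grignard formation followed by 1,2-addition to a non-enolisable aldehyde should give the secondary carbinol cleanly; the new centre forms racemic and is erased in step 2.

**Step 2**
Reactants: 4 furan-2-yl(phenyl)methanol
Product: 7 3-hydroxy-2-phenyl-4H-pyran-4-one, via Achmatowicz hemiacetal 5 (not isolated), via 4-chloro enone 6 (not isolated)
Conditions: Cl2 (2.1 equiv), MeCN–H2O, −10 °C; then reflux
Reagents that add atoms: water, O
Why: Achmatowicz oxidative ring expansion of the 2-furylcarbinol by aqueous chlorine gives hemiacetal 5, a second equivalent chlorinates the enone at C4, and hot aqueous acid then trades the C6 hydroxyl and C4 chloride for the 4-oxo group and enolises to the aromatic pyranone (the one-pot sequence used to make maltol from 1-(furan-2-yl)ethanol), erasing every sp3 centre.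

**Step 3**
Reactants: 7 3-hydroxy-2-phenyl-4H-pyran-4-one
Product: 8 3-methoxy-2-phenyl-4H-pyran-4-one
Conditions: MeI, K2CO3, acetone, reflux
Reagents that add atoms: iodomethane, CI
Why: Williamson O-alkylation of the acidic enolic 3-OH, as in the methylation of maltol, should be straightforward.

**Step 4**
Reactants: 8 3-methoxy-2-phenyl-4H-pyran-4-one
Product: 9 5-iodo-3-methoxy-2-phenyl-4H-pyran-4-one
Conditions: NIS, TFA, MeCN, 60 °C, dark
Reagents that add atoms: N-iodosuccinimide, O=C1CCC(=O)N1I
Why: Electrophilic iodination of 4-pyranones occurs α to the carbonyl, and C5 is the β-carbon of the ring enol ether O1–C6=C5 and the only free nucleophilic position, the phenyl ring being deactivated by the pyranone.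

**Step 5**
Reactants: 9 5-iodo-3-methoxy-2-phenyl-4H-pyran-4-one; 10 dimethyl squarate
Product: 12 4-hydroxy-2,3-dimethoxy-4-(5-methoxy-4-oxo-6-phenyl-4H-pyran-3-yl)cyclobut-2-en-1-one (racemic), via pyranonylmagnesium chloride 11 (not isolated)
Conditions: iPrMgCl·LiCl (1.05 equiv), THF, −40 °C; cannulate into 10 (1.5 equiv), THF, −78 °C; aq NH4Cl, −78 °C
Reagents that add atoms: none
Why: Iodine–magnesium exchange with the turbo-Grignard is fast at −40 °C on an sp2 C–I bond next to a carbonyl and should outrun addition to the pyranone; the heteroaryl Grignard then adds 1,2 to one of the two equivalent squarate carbonyls (standard organometallic addition to squarate esters), inverse addition to excess 10 holding back bis-addition, and the racemic carbinol centre is erased in step 6.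

**Step 6**
Reactants: 12 4-hydroxy-2,3-dimethoxy-4-(5-methoxy-4-oxo-6-phenyl-4H-pyran-3-yl)cyclobut-2-en-1-one
Product: 15 5,8-dihydroxy-3,6,7-trimethoxyflavone, via dienylketene 13 (not isolated), via ring-fused dienone 14 (not isolated)
Conditions: degassed toluene (0.02 M), reflux, Ar; evaporate under Ar
Reagents that add atoms: none
Why: Heating breaks the cyclobutenone C1–C4 bond in a 4π conrotatory opening to the (Z)-dienylketene 13, the donor hydroxyl turning outward so that the pyranone ends up cis to the ketene. A 6π disrotatory electrocyclisation over the ketene C=C, the central C=C and the pyranone C5=C6 bond then joins the ketene carbon to pyranone C6 (the future C8–C8a bond), closing ring A as a six-membered carbocycle in dienone 14, and enolisation aromatises it to the 5,8-hydroquinone 15. The closest known reaction type is the Moore rearrangement of squarate-derived 4-aryl- and 4-alkenyl-4-hydroxycyclobutenones to hydroquinones. No stereocentre survives, because the carbinol carbon and the ring-fusion C–H carbon both become aromatic. The step needs torquoselectivity, secured by the outward preference of the hydroxyl, and regioselective closure, secured because the attached pyranone carbon has only one alkene partner (C6–H), its other neighbour being the carbonyl carbon. Exclusion of oxygen should keep the hydroquinone from going on to the quinone.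

**Step 7**
Reactants: 15 5,8-dihydroxy-3,6,7-trimethoxyflavone
Product: 16 5-hydroxy-3,6,7,8-tetramethoxyflavone
Conditions: MeI (1.1 equiv), K2CO3 (1.1 equiv), degassed acetone, rt to 40 °C, Ar
Reagents that add atoms: iodomethane, CI
Why: Williamson methylation should take only the free 8-OH, because the 5-OH is held in a strong hydrogen bond to the C4 carbonyl and is far less acidic and nucleophilic (the usual basis of partial methylation of 5-hydroxyflavones), while one equivalent of MeI and exclusion of air guard against over-alkylation and quinone formation.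

**Compound list**
1 | furfural | O=Cc1ccco1 | starting material
2 | bromobenzene | Brc1ccccc1 | starting material
3 | phenylmagnesium bromide | Br[Mg]c1ccccc1 | intermediate
4 | furan-2-yl(phenyl)methanol (racemic) | OC(c1ccco1)c1ccccc1 | intermediate
5 | 6-hydroxy-2-phenyl-2H-pyran-3(6H)-one (Achmatowicz hemiacetal, racemic anomeric mixture) | O=C1C=CC(O)OC1c1ccccc1 | intermediate
6 | 4-chloro-6-hydroxy-2-phenyl-2H-pyran-3(6H)-one (racemic anomeric mixture) | O=C1C(Cl)=CC(O)OC1c1ccccc1 | intermediate
7 | 3-hydroxy-2-phenyl-4H-pyran-4-one | O=c1ccoc(-c2ccccc2)c1O | intermediate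
8 | 3-methoxy-2-phenyl-4H-pyran-4-one | COc1c(-c2ccccc2)occc1=O | intermediate
9 | 5-iodo-3-methoxy-2-phenyl-4H-pyran-4-one | COc1c(-c2ccccc2)occ(I)c1=O | intermediate
10 | dimethyl squarate | COC1=C(OC)C(=O)C1=O | starting material
11 | (5-methoxy-4-oxo-6-phenyl-4H-pyran-3-yl)magnesium chloride (LiCl complex) | COc1c(-c2ccccc2)occ([Mg]Cl)c1=O | intermediate
12 | 4-hydroxy-2,3-dimethoxy-4-(5-methoxy-4-oxo-6-phenyl-4H-pyran-3-yl)cyclobut-2-en-1-one (racemic) | COC1=C(OC)C(O)(c2coc(-c3ccccc3)c(OC)c2=O)C1=O | intermediate
13 | (3Z)-4-hydroxy-2,3-dimethoxy-4-(5-methoxy-4-oxo-6-phenyl-4H-pyran-3-yl)buta-1,3-dien-1-one (dienylketene) | O=C=C(OC)/C(OC)=C(/O)c1coc(-c2ccccc2)c(OC)c1=O | intermediate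
14 | 5-hydroxy-3,6,7-trimethoxy-2-phenyl-4H-chromene-4,8(8aH)-dione (ring-fused dienone, racemic) | O=C1C(OC)=C(OC)C(O)=C2C(=O)C(OC)=C(-c3ccccc3)OC12 | intermediate
15 | 5,8-dihydroxy-3,6,7-trimethoxyflavone | COc1c(OC)c(O)c2c(=O)c(OC)c(-c3ccccc3)oc2c1O | intermediate
16 | 5-hydroxy-3,6,7,8-tetramethoxyflavone | COc1c(OC)c(O)c2c(=O)c(OC)c(-c3ccccc3)oc2c1OC | target

**Totals**
Total step count: 7. Longest linear sequence: 7 steps (1 and 2 to 16; dimethyl squarate 10 enters at step 5).

**Steps most likely to fail**

Risk 1, step 5. The magnesiated pyranone may unravel by β-elimination of the ring oxygen, or the isopropyl Grignard may add conjugatively at C6 before exchange takes place; the adduct alkoxide may also invite a second addition to the squarate. The fallback sets out from 9. Activated zinc dust (LiCl, THF, 25–40 °C) is inserted directly into the C–I bond to give (5-methoxy-4-oxo-6-phenyl-4H-pyran-3-yl)zinc iodide F1, a much less basic nucleophile made without any alkyl-metal exchange reagent. MgCl2-promoted 1,2-addition of F1 to dimethyl squarate 10 then returns to the route at 12.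

Risk 2, step 6. The free tertiary carbinol may undergo an acid-triggered 1,2-shift before ring opening, and the electron-rich hydroquinone may be lost to aerial oxidation during heating and isolation. The fallback sets out from 12 and never passes through a free hydroquinone.
- Silylation (TESOTf, 2,6-lutidine, CH2Cl2, −78 °C) gives 2,3-dimethoxy-4-(5-methoxy-4-oxo-6-phenyl-4H-pyran-3-yl)-4-(triethylsilyloxy)cyclobut-2-en-1-one F2.
- Thermolysis in toluene runs the same cascade through (3Z)-2,3-dimethoxy-4-(5-methoxy-4-oxo-6-phenyl-4H-pyran-3-yl)-4-(triethylsilyloxy)buta-1,3-dien-1-one F3 and 3,6,7-trimethoxy-2-phenyl-5-(triethylsilyloxy)-4H-chromene-4,8(8aH)-dione F4. It should deliver the mono-protected 8-hydroxy-3,6,7-trimethoxy-5-(triethylsilyloxy)flavone F5.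
- Methylation of the only free phenol (MeI, K2CO3, acetone) gives 3,6,7,8-tetramethoxy-5-(triethylsilyloxy)flavone F6.
- Desilylation with TBAF in THF at 0 °C rejoins the route at 16.

Risk 3, step 2. In the HCl-rich one-pot medium the furylcarbinol may undergo acid-mediated Piancatelli-type rearrangement, and chlorination may run past the mono-chloro stage or onto the enolic product. The fallback sets out from 4 and replaces chlorine by a stepwise sequence.
- Buffered Achmatowicz oxidation (NBS, NaHCO3, THF–H2O, 0 °C) gives hemiacetal 5, now isolated.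
- Acetalisation (HC(OMe)3, BF3·OEt2, CH2Cl2, 0 °C) gives 6-methoxy-2-phenyl-2H-pyran-3(6H)-one F7.
- Nucleophilic epoxidation of the enone (H2O2, NaHCO3, MeOH, 0 °C) gives 2-methoxy-4-phenyl-3,7-dioxabicyclo[4.1.0]heptan-5-one F8.
- Hot dilute H2SO4 opens the epoxide, expels methanol and enolises, coming back to the route at 7.

**Further compounds**
F1 | step 5 | (5-methoxy-4-oxo-6-phenyl-4H-pyran-3-yl)zinc iodide | COc1c(-c2ccccc2)occ([Zn]I)c1=O
F2 | step 6 | 2,3-dimethoxy-4-(5-methoxy-4-oxo-6-phenyl-4H-pyran-3-yl)-4-(triethylsilyloxy)cyclobut-2-en-1-one (racemic) | COC1=C(OC)C(O[Si](CC)(CC)CC)(c2coc(-c3ccccc3)c(OC)c2=O)C1=O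
F3 | step 6 | (3Z)-2,3-dimethoxy-4-(5-methoxy-4-oxo-6-phenyl-4H-pyran-3-yl)-4-(triethylsilyloxy)buta-1,3-dien-1-one | O=C=C(OC)/C(OC)=C(/O[Si](CC)(CC)CC)c1coc(-c2ccccc2)c(OC)c1=O
F4 | step 6 | 3,6,7-trimethoxy-2-phenyl-5-(triethylsilyloxy)-4H-chromene-4,8(8aH)-dione (racemic) | O=C1C(OC)=C(OC)C(O[Si](CC)(CC)CC)=C2C(=O)C(OC)=C(-c3ccccc3)OC12
F5 | step 6 | 8-hydroxy-3,6,7-trimethoxy-5-(triethylsilyloxy)flavone | COc1c(OC)c(O[Si](CC)(CC)CC)c2c(=O)c(OC)c(-c3ccccc3)oc2c1O
F6 | step 6 | 3,6,7,8-tetramethoxy-5-(triethylsilyloxy)flavone | COc1c(OC)c(O[Si](CC)(CC)CC)c2c(=O)c(OC)c(-c3ccccc3)oc2c1OC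
F7 | step 2 | 6-methoxy-2-phenyl-2H-pyran-3(6H)-one (racemic anomeric mixture) | COC1C=CC(=O)C(c2ccccc2)O1
F8 | step 2 | 2-methoxy-4-phenyl-3,7-dioxabicyclo[4.1.0]heptan-5-one (racemic) | COC1OC(c2ccccc2)C(=O)C2OC12
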